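**Plan**

- Retrosynthesis: the two benzyl ethers and the two methyl ethers beside the bridge are removed first (tetraol 14). Each central ring is then cut at two bonds: bridge-bearing carbon to chain-bearing carbon, and the oxygen-bearing carbon next to the bridge to its CH neighbour (four bonds in all).
- Enabling feature: the bridging CH2 and the two ring carbons it links are the CH–CH2–CH backbone of tetraethyl propane-1,1,3,3-tetracarboxylate 11. In each ring that carbon lies between the chain-bearing carbon (β-carbon of ynone 10) and an oxygen-bearing carbon (an ester carbonyl of 11); the remaining CH–C(O)–CH unit is the α-carbon, carbonyl and methyl of 10.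
- Forward: ynone 10 is made in four steps from benzyl alcohol 1 (bromide, propargylation, desilylation, acylation); both resorcinol rings then close together on 11 in step 5.
- End game: silylation of the two unhindered hydroxyls para to the bridge, methylation of the two beside it, desilylation, hydrogenolysis.
- Stereochemistry: the target is achiral. The enone geometry of 12 and the quaternary carbons of 13 are transient and vanish on aromatisation. Remark: 1, 3, 7 and 11 are taken as purchasable.

Key step: step 5

**Step 1**
Reactants: 1 4-(benzyloxy)-3-methoxybenzyl alcohol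
Product: 2 4-(benzyloxy)-3-methoxybenzyl bromide
Conditions: PBr3 (0.4 equiv), Et2O, 0 °C
Reagents that add atoms: phosphorus tribromide, BrP(Br)Br
Why: Bromination of an activated benzylic alcohol through its phosphite ester and bromide displacement should be fast at 0 °C and leaves both aryl ethers untouched.

**Step 2**
Reactants: 2 4-(benzyloxy)-3-methoxybenzyl bromide; 3 1-(trimethylsilyl)propyne
Product: 5 {4-[4-(benzyloxy)-3-methoxyphenyl]but-1-yn-1-yl}trimethylsilane, via 3-(trimethylsilyl)prop-2-ynyllithium 4 (not isolated)
Conditions: 3, n-BuLi, THF, −78 to −20 °C; then 2, −78 °C to rt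
Reagents that add atoms: none
Why: Propargylic lithiation of the silylpropyne followed by SN2 alkylation of the reactive benzylic bromide should deliver the homopropargyl arene, the silyl group directing attack to the propargylic rather than the allenyl terminus.

**Step 3**
Reactants: 5 {4-[4-(benzyloxy)-3-methoxyphenyl]but-1-yn-1-yl}trimethylsilane
Product: 6 1-(benzyloxy)-4-(but-3-yn-1-yl)-2-methoxybenzene
Conditions: K2CO3, MeOH–THF, rt
Reagents that add atoms: none
Why: Methanolysis of the alkynyl–silicon bond (protodesilylation) is a standard mild unmasking of a terminal alkyne and does not affect the benzyl ether.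

**Step 4**
Reactants: 6 1-(benzyloxy)-4-(but-3-yn-1-yl)-2-methoxybenzene; 7 N-methoxy-N-methylacetamide
Product: 10 6-[4-(benzyloxy)-3-methoxyphenyl]hex-3-yn-2-one, via lithium acetylide 8 (not isolated), via lithium hemiaminal alkoxide 9 (not isolated)
Conditions: n-BuLi, THF, −78 °C; then 7, −78 to 0 °C; cold 1 M HCl quench
Reagents that add atoms: none
Why: Weinreb ketone synthesis, in which the chelated tetrahedral adduct 9 survives until the quench and so prevents over-addition, while the cold acidic quench keeps the released amine protonated and away from the ynone.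

**Step 5**
Reactants: 10 6-[4-(benzyloxy)-3-methoxyphenyl]hex-3-yn-2-one (2.1 equiv); 11 tetraethyl propane-1,1,3,3-tetracarboxylate
Product: 14 4,4'-methylenebis(5-{2-[4-(benzyloxy)-3-methoxyphenyl]ethyl}benzene-1,3-diol), via bis-enone tetraester 12 (not isolated), via bis(cyclohexenedione) diester 13 (not isolated)
Conditions: KOt-Bu (0.2 equiv), THF, 0 °C to rt, argon, until both additions are complete; then NaOEt (6 equiv), EtOH, 60 °C; then aq. NaOH, reflux; then aq. HCl to pH 2, 40 °C
Reagents that add atoms: none
Why: Proposed new method: each tertiary malonate anion of 11 adds in conjugate fashion to the chain-bearing alkyne carbon of 10 (the vinyl anion is quenched by the next malonate C–H, so the base turns over) and 12 holds no acidic malonate hydrogen before any ring forms; ethoxide then generates the methyl ketone enolate of each arm, which attacks one of the geminal esters in a 6-(enolendo)-exo-trig Claisen closure to give the two cyclohexenedione rings of 13, held as stabilised enolates. The closest known reaction is the Michael–Claisen synthesis of resorcylic esters from malonate anions and acetylenic ketones; what is new is the twofold use of a 2-substituted malonate, which leaves a quaternary ring carbon that can aromatise only by giving up its ester. That ester should be removed by hydroxide (saponification, then decarboxylation of the vinylogous β-keto acid on acidification), after which tautomerisation delivers both resorcinol rings. Both rings close by the same mode, and since the two quaternary centres of 13 are erased no stereochemistry needs control. Regiochemistry is fixed by ring size, because only malonate-carbon attack at the β-carbon followed by methyl-to-ester closure gives a six-membered ring, and the E and Z enones of 12 should interconvert through the γ-dienolate and funnel into the Z isomer that can cyclise. The selectivity the step needs is loss of the ester rather than loss of the bridge from the dienone, which is served by completing both conjugate additions under catalytic base before stoichiometric ethoxide is introduced.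

**Step 6**
Reactants: 14 4,4'-methylenebis(5-{2-[4-(benzyloxy)-3-methoxyphenyl]ethyl}benzene-1,3-diol)
Product: 15 2,2'-methylenebis(3-{2-[4-(benzyloxy)-3-methoxyphenyl]ethyl}-5-[(triisopropylsilyl)oxy]phenol)
Conditions: i-Pr3SiCl (2.1 equiv), imidazole, DMF, 0 °C
Reagents that add atoms: chlorotriisopropylsilane, CC(C)[Si](Cl)(C(C)C)C(C)C
Why: Sterically controlled silylation with a bulky silyl chloride should take the two hydroxyls flanked only by ring hydrogens (para to the bridge), the two beside the bridge being shielded by the opposite aryl ring and tied up in mutual hydrogen bonding.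

**Step 7**
Reactants: 15 2,2'-methylenebis(3-{2-[4-(benzyloxy)-3-methoxyphenyl]ethyl}-5-[(triisopropylsilyl)oxy]phenol)
Product: 16 bis(2-{2-[4-(benzyloxy)-3-methoxyphenyl]ethyl}-6-methoxy-4-[(triisopropylsilyl)oxy]phenyl)methane
Conditions: MeI (excess), K2CO3, acetone, reflux
Reagents that add atoms: iodomethane, CI
Why: Williamson O-methylation of the two remaining phenols, under carbonate conditions that triisopropylsilyl aryl ethers and benzyl ethers tolerate.

**Step 8**
Reactants: 16 bis(2-{2-[4-(benzyloxy)-3-methoxyphenyl]ethyl}-6-methoxy-4-[(triisopropylsilyl)oxy]phenyl)methane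
Product: 17 4,4'-methylenebis(3-{2-[4-(benzyloxy)-3-methoxyphenyl]ethyl}-5-methoxyphenol)
Conditions: Bu4NF, THF, 0 °C; aq. NH4Cl
Reagents that add atoms: none
Why: Fluoride-mediated cleavage of the aryl silyl ethers is selective for silicon and leaves the methyl and benzyl ethers in place.

**Step 9**
Reactants: 17 4,4'-methylenebis(3-{2-[4-(benzyloxy)-3-methoxyphenyl]ethyl}-5-methoxyphenol)
Product: 18 4,4'-methylenebis{3-[2-(4-hydroxy-3-methoxyphenyl)ethyl]-5-methoxyphenol} (CNP0079383.0)
Conditions: H2 (1 atm), 10% Pd/C, EtOAc–MeOH, rt
Reagents that add atoms: none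
Why: Catalytic hydrogenolysis of the two benzyl aryl ethers should be clean because the molecule holds no other reducible group and the diarylmethane and bibenzyl C–C bonds are inert.

**Compound list**

1 | 4-(benzyloxy)-3-methoxybenzyl alcohol | COc1cc(CO)ccc1OCc1ccccc1 | starting material
2 | 4-(benzyloxy)-3-methoxybenzyl bromide | COc1cc(CBr)ccc1OCc1ccccc1 | intermediate
3 | 1-(trimethylsilyl)propyne | CC#C[Si](C)(C)C | starting material
4 | 3-(trimethylsilyl)prop-2-ynyllithium (not isolated) | [Li]CC#C[Si](C)(C)C | intermediate
5 | {4-[4-(benzyloxy)-3-methoxyphenyl]but-1-yn-1-yl}trimethylsilane | COc1cc(CCC#C[Si](C)(C)C)ccc1OCc1ccccc1 | intermediate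
6 | 1-(benzyloxy)-4-(but-3-yn-1-yl)-2-methoxybenzene | COc1cc(CCC#C)ccc1OCc1ccccc1 | intermediate
7 | N-methoxy-N-methylacetamide | CC(=O)N(C)OC | starting material
8 | lithium acetylide of 6 (not isolated) | COc1cc(CCC#C[Li])ccc1OCc1ccccc1 | intermediate
9 | lithium hemiaminal alkoxide from 8 and 7 (not isolated) | COc1cc(CCC#CC(C)(O[Li])N(C)OC)ccc1OCc1ccccc1 | intermediate
10 | 6-[4-(benzyloxy)-3-methoxyphenyl]hex-3-yn-2-one | CC(=O)C#CCCc1ccc(OCc2ccccc2)c(OC)c1 | intermediate
11 | tetraethyl propane-1,1,3,3-tetracarboxylate | CCOC(=O)C(CC(C(=O)OCC)C(=O)OCC)C(=O)OCC | starting material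
12 | tetraethyl 1,3-bis{1-[4-(benzyloxy)-3-methoxyphenyl]-5-oxohex-3-en-3-yl}propane-1,1,3,3-tetracarboxylate (interconverting alkene isomers, geometry not fixed; not isolated) | CCOC(=O)C(CC(C(=O)OCC)(C(=O)OCC)C(CCc1ccc(OCc2ccccc2)c(OC)c1)=CC(C)=O)(C(=O)OCC)C(CCc1ccc(OCc2ccccc2)c(OC)c1)=CC(C)=O | intermediate
13 | diethyl 1,1'-methylenebis(2-{2-[4-(benzyloxy)-3-methoxyphenyl]ethyl}-4,6-dioxocyclohex-2-ene-1-carboxylate) (diastereomer mixture, present as its bis-enolate; not isolated) | CCOC(=O)C1(CC2(C(=O)OCC)C(=O)CC(=O)C=C2CCc2ccc(OCc3ccccc3)c(OC)c2)C(=O)CC(=O)C=C1CCc1ccc(OCc2ccccc2)c(OC)c1 | intermediate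
14 | 4,4'-methylenebis(5-{2-[4-(benzyloxy)-3-methoxyphenyl]ethyl}benzene-1,3-diol) | Oc1cc(O)cc(CCc2ccc(OCc3ccccc3)c(OC)c2)c1Cc1c(O)cc(O)cc1CCc1ccc(OCc2ccccc2)c(OC)c1 | intermediate
15 | 2,2'-methylenebis(3-{2-[4-(benzyloxy)-3-methoxyphenyl]ethyl}-5-[(triisopropylsilyl)oxy]phenol) | CC(C)[Si](C(C)C)(C(C)C)Oc1cc(O)c(Cc2c(O)cc(O[Si](C(C)C)(C(C)C)C(C)C)cc2CCc2ccc(OCc3ccccc3)c(OC)c2)c(CCc2ccc(OCc3ccccc3)c(OC)c2)c1 | intermediate
16 | bis(2-{2-[4-(benzyloxy)-3-methoxyphenyl]ethyl}-6-methoxy-4-[(triisopropylsilyl)oxy]phenyl)methane | CC(C)[Si](C(C)C)(C(C)C)Oc1cc(OC)c(Cc2c(OC)cc(O[Si](C(C)C)(C(C)C)C(C)C)cc2CCc2ccc(OCc3ccccc3)c(OC)c2)c(CCc2ccc(OCc3ccccc3)c(OC)c2)c1 | intermediate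
17 | 4,4'-methylenebis(3-{2-[4-(benzyloxy)-3-methoxyphenyl]ethyl}-5-methoxyphenol) | Oc1cc(OC)c(Cc2c(OC)cc(O)cc2CCc2ccc(OCc3ccccc3)c(OC)c2)c(CCc2ccc(OCc3ccccc3)c(OC)c2)c1 | intermediate
18 | 4,4'-methylenebis{3-[2-(4-hydroxy-3-methoxyphenyl)ethyl]-5-methoxyphenol} (CNP0079383.0, achiral) | COc1cc(CCc2cc(O)cc(OC)c2Cc2c(CCc3ccc(O)c(OC)c3)cc(O)cc2OC)ccc1O | target

**Step count and risks**

Total steps: 9. Longest linear sequence: 9 steps (1 to 18); 3, 7 and 11 enter as purchased materials.

Steps most likely to fail:

Step 5. Three processes could divert it. The anion of 11 may revert by retro-Michael cleavage before it is trapped by the ynone. The alkoxide may compete with the hindered carbanion in conjugate addition. At the dienone stage a ring may aromatise by expelling the bridge (toward a quinone methide or a methylenemalonate) instead of its ester. The fallback forms the bridge by electrophilic aromatic substitution and uses only established reactions. It sets out from 10, which with diethyl malonate and NaOEt in EtOH at reflux (the established Michael–Claisen aromatisation of an unsubstituted malonate) should give ethyl 6-{2-[4-(benzyloxy)-3-methoxyphenyl]ethyl}-2,4-dihydroxybenzoate F1. Saponification and decarboxylation (aq. NaOH, reflux, then HCl) should give 5-{2-[4-(benzyloxy)-3-methoxyphenyl]ethyl}benzene-1,3-diol F2. Acid-catalysed condensation of F2, used in excess, with half an equivalent of aqueous formaldehyde should link two rings through the position next to the side chain (para to one hydroxyl, ortho to the other), and so comes back to the route at 14. The isomer linked between the hydroxyls and any oligomers would have to be separated and unreacted F2 recycled.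

Step 6. Steric discrimination between the hydroxyls para to the bridge and those beside it may be insufficient, leading to silylation at the wrong oxygen or over-silylation. The fallback replaces steric control by a tether and sets out from 14. Phenylboronic acid in toluene with azeotropic removal of water should, under thermodynamic control, form the eight-membered cyclic phenylboronate of the two bridge-flanking hydroxyls F3, since only that pair can chelate boron. Silylation of the two free hydroxyls (i-Pr3SiOTf, 2,6-lutidine, CH2Cl2, −78 to 0 °C) should give the bis(triisopropylsilyl) ether of the boronate F4. Mild hydrolysis of the boronate in aqueous THF returns to the route at 15.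

Step 4. The acetylide may be quenched by proton transfer from the acetamide methyl group, and the liberated N,O-dimethylhydroxylamine may add to the ynone in conjugate fashion during the quench. The fallback changes the oxidation level of the electrophile and sets out from 6. Its lithium acetylide 8 should add to acetaldehyde (THF, −78 °C) to give racemic 6-[4-(benzyloxy)-3-methoxyphenyl]hex-3-yn-2-ol F5. Oxidation of the propargylic alcohol with MnO2 in CH2Cl2 (or Dess–Martin periodinane) comes back to the route at 10.

**Further compounds**

F1 | step 5 | ethyl 6-{2-[4-(benzyloxy)-3-methoxyphenyl]ethyl}-2,4-dihydroxybenzoate | CCOC(=O)c1c(O)cc(O)cc1CCc1ccc(OCc2ccccc2)c(OC)c1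
F2 | step 5 | 5-{2-[4-(benzyloxy)-3-methoxyphenyl]ethyl}benzene-1,3-diol | Oc1cc(O)cc(CCc2ccc(OCc3ccccc3)c(OC)c2)c1
F3 | step 6 | cyclic phenylboronate of 14 across the two bridge-flanking hydroxyls (12H-dibenzo[d,g][1,3,2]dioxaborocine core) | c1ccccc1B1Oc2cc(O)cc(CCc3ccc(OCc4ccccc4)c(OC)c3)c2Cc2c(O1)cc(O)cc2CCc2ccc(OCc3ccccc3)c(OC)c2
F4 | step 6 | bis(triisopropylsilyl) ether of F3 | c1ccccc1B1Oc2cc(O[Si](C(C)C)(C(C)C)C(C)C)cc(CCc3ccc(OCc4ccccc4)c(OC)c3)c2Cc2c(O1)cc(O[Si](C(C)C)(C(C)C)C(C)C)cc2CCc2ccc(OCc3ccccc3)c(OC)c2
F5 | step 4 | 6-[4-(benzyloxy)-3-methoxyphenyl]hex-3-yn-2-ol (racemic) | CC(O)C#CCCc1ccc(OCc2ccccc2)c(OC)c1
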